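The route rests on disconnecting the pyranone of the flavone half (ring C: O1, C2, C3, C4) from an intact (2R)-flavanone–biaryl core. In one palladium-catalysed operation iodophenol 14, carbon monoxide and arylacetylene 15 are joined, forming C4a–C4, C4–C3 and O1–C2 and closing that ring. The step exploits the way this ring is fused: O1/C8a lies next to the aryl-bearing C8, and in 14 the iodine (future C4a) sits between a benzyloxy group (future C5) and the only hydroxyl able to cyclise (future C8a), so only the 8-aryl flavone can form. Precursor 14 is the penta-O-benzyl (2R)-flavanone whose ring B carries a 4-benzyloxy-2,6-dihydroxy-3-iodophenyl group.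

Key step: step 11

Assumption: the target defines only C2 of the flavanone (R); the hindered biaryl axis between flavanone ring B and flavone C8 is not specified and is left uncontrolled, so rotamers may be observed.

Step 1
Reactants: 1 phloroglucinol
Product: 2 5-(benzyloxy)benzene-1,3-diol
Conditions: BnBr (0.5 equiv), K2CO3, DMF, 0 °C → rt
Reagents that add atoms: benzyl bromide, BrCc1ccccc1
Why: Williamson etherification under statistical control in a polar aprotic solvent that favours O-alkylation; with the triol in excess the monoether should predominate and is separable from recovered 1 and the higher ethers.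

Step 2
Reactants: 2 5-(benzyloxy)benzene-1,3-diol
Product: 3 1-(benzyloxy)-3,5-bis(methoxymethoxy)benzene
Conditions: MOMCl, i-Pr2NEt, CH2Cl2, 0 °C → rt
Reagents that add atoms: chloromethyl methyl ether, COCCl
Why: Standard O-alkylation of both phenols gives two acetal ethers that later direct metalation and can be removed with acid without touching benzyl ethers.

Step 3
Reactants: 4 3,4-bis(benzyloxy)benzaldehyde
Product: 5 4,5-bis(benzyloxy)-2-bromobenzaldehyde
Conditions: Br2, NaOAc, AcOH, rt
Reagents that add atoms: bromine, BrBr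
Why: Electrophilic aromatic bromination goes para to the 3-benzyloxy group and ortho to the formyl group, the one strongly activated unhindered position, while acetate buffers HBr so the benzyl ethers survive.

Step 4
Reactants: 3 1-(benzyloxy)-3,5-bis(methoxymethoxy)benzene, 5 4,5-bis(benzyloxy)-2-bromobenzaldehyde
Product: 8 4,5-bis(benzyloxy)-2-[4-(benzyloxy)-2,6-bis(methoxymethoxy)phenyl]benzaldehyde, via aryllithium 6 (not isolated), via arylzinc chloride 7 (not isolated)
Conditions: n-BuLi, THF, 0 °C; ZnCl2, 0 °C → rt; then 5, Pd(OAc)2 (2 mol %), SPhos (4 mol %), THF, 60 °C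
Reagents that add atoms: none
Why: Directed ortho-metalation occurs at the carbon flanked by the two methoxymethoxy groups, transmetalation to zinc gives a nucleophile that tolerates the aldehyde, and Negishi cross-coupling with an electron-rich biarylphosphine is established for tri-ortho-substituted biaryls.

Step 5
Reactants: 9 2,4,6-trihydroxyacetophenone
Product: 10 1-[2,4-bis(benzyloxy)-6-hydroxyphenyl]ethan-1-one
Conditions: BnBr (2.1 equiv), K2CO3, DMF, rt
Reagents that add atoms: benzyl bromide, BrCc1ccccc1
Why: Williamson benzylation takes the para hydroxyl and one ortho hydroxyl, whereas the remaining ortho hydroxyl is hydrogen-bonded to the acetyl group and should stay free.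

Step 6
Reactants: 10 1-[2,4-bis(benzyloxy)-6-hydroxyphenyl]ethan-1-one, 8 4,5-bis(benzyloxy)-2-[4-(benzyloxy)-2,6-bis(methoxymethoxy)phenyl]benzaldehyde
Product: 11 (E)-2'-hydroxychalcone (full name in the compound list)
Conditions: KOH (50 % aq.), EtOH/THF, rt
Reagents that add atoms: none
Why: Claisen–Schmidt condensation, in which the enolate of 10 adds to the non-enolisable aldehyde and the aldol dehydrates to the E-enone; MOM and benzyl ethers are inert to hydroxide and the chalcone phenoxide, the resting state in strong base, does not cyclise.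

Step 7
Reactants: 11 (E)-2'-hydroxychalcone
Product: 12 (2R)-flavanone bis(methoxymethyl) ether (full name in the compound list)
Conditions: 9-amino-9-deoxy-epi-quinine or -epi-quinidine N'-[3,5-bis(trifluoromethyl)phenyl]thiourea (20 mol %, pseudoenantiomer giving (2R)-12), toluene, rt → 40 °C
Reagents that add atoms: none
Why: Organocatalytic asymmetric intramolecular oxa-Michael addition (6-endo-trig), in which the quinuclidine nitrogen deprotonates the 2'-hydroxyl while the thiourea binds the enone carbonyl, so the phenoxide attacks one face of the β-carbon within the chiral ion pair and sets C2; the catalyst pseudoenantiomer is chosen for the (R) sense by a trial run.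

Step 8
Reactants: 12 (2R)-flavanone bis(methoxymethyl) ether
Product: 13 (2R)-flavanone resorcinol (full name in the compound list)
Conditions: HCl (1.25 M in MeOH), THF, 0 °C → rt
Reagents that add atoms: none
Why: Acid-catalysed acetal exchange with methanol removes both methoxymethyl groups under conditions that leave benzyl ethers intact and should not open the flavanone, whose C2 centre is labile to base but not to mild acid at room temperature.

Step 9
Reactants: 13 (2R)-flavanone resorcinol
Product: 14 (2R)-5,7-bis(benzyloxy)-2-{4,5-bis(benzyloxy)-2-[4-(benzyloxy)-2,6-dihydroxy-3-iodophenyl]phenyl}chroman-4-one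
Conditions: NIS (1.0 equiv), CH2Cl2/MeCN, −20 → 0 °C
Reagents that add atoms: N-iodosuccinimide, O=C1CCC(=O)N1I
Why: Electrophilic aromatic iodination, in which the free resorcinol ring is by far the most nucleophilic arene, its two open positions are equivalent by symmetry (each ortho to one hydroxyl and para to the other), and one equivalent of reagent at low temperature should stop at the monoiodide.

Step 10
Reactants: 4 3,4-bis(benzyloxy)benzaldehyde
Product: 15 3,4-bis(benzyloxy)phenylacetylene
Conditions: dimethyl (1-diazo-2-oxopropyl)phosphonate, K2CO3, MeOH/THF, rt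
Reagents that add atoms: dimethyl (1-diazo-2-oxopropyl)phosphonate, COP(=O)(OC)C(=[N+]=[N-])C(C)=O
Why: Ohira–Bestmann (Seyferth–Gilbert) homologation, in which methanolysis of the reagent gives the diazomethylphosphonate anion that adds to the aldehyde and, after loss of phosphate and N2 and a 1,2-shift, delivers the terminal alkyne under conditions mild to benzyl ethers.

Step 11
Reactants: 14 (2R)-5,7-bis(benzyloxy)-2-{4,5-bis(benzyloxy)-2-[4-(benzyloxy)-2,6-dihydroxy-3-iodophenyl]phenyl}chroman-4-one, 15 3,4-bis(benzyloxy)phenylacetylene, 16 carbon monoxide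
Product: 19 heptabenzyl ether of the target (flavone 7-OH free), via ynone 17 (not isolated), via diethylaminoenone 18 (not isolated)
Conditions: PdCl2(PPh3)2 (5 mol %), CO (1 atm), Et2NH (5 equiv), DMF, 40 °C
Reagents that add atoms: none
Why: Zerovalent palladium (formed in situ from PdCl2(PPh3)2) inserts into the C–I bond of 14, CO insertion gives an aroylpalladium iodide and copper-free coupling with the acetylide of 15 releases ynone 17, which creates C4a–C4 and C4–C3; Et2NH then adds to the ynone to give β-aminoenone 18, and the phenol next to the new ketone displaces the amine by conjugate addition–elimination to form O1–C2. The closest known reaction type is the palladium-catalysed carbonylative Sonogashira annulation of ortho-iodophenols with terminal alkynes to flavones. The one ring formed, the pyranone (ring C of the flavone half), closes in an overall 6-endo-dig sense on the ynone, realised as a 6-endo-trig attack on 18 followed by loss of Et2NH. No stereocentre is created: C2 of the flavanone is carried through unchanged and the biaryl axis is left as it forms. The step needs regioselectivity (O1 beside C8), 6-endo over 5-exo closure (flavone, not aurone) and an intact flavanone; the first is fixed by the substrate, since only the hydroxyl ortho to iodine can reach the ynone while the other flank carries a benzyl ether, the second by routing the closure through the enaminone with the secondary amine present from the start, and the third by the weakly basic medium at 40 °C, in which the C3 protons of the flavanone should not be removed.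

Step 12
Reactants: 19 heptabenzyl ether of the target (flavone 7-OH free)
Product: 20 target, 8-{2-[(2R)-5,7-dihydroxy-4-oxochroman-2-yl]-4,5-dihydroxyphenyl}-2-(3,4-dihydroxyphenyl)-5,7-dihydroxy-4H-chromen-4-one
Conditions: H2 (1 atm), Pd/C (10 wt %), EtOAc/MeOH, rt
Reagents that add atoms: none
Why: Heterogeneous hydrogenolysis cleaves all seven O-benzyl groups as toluene at room temperature, where the flavone C2=C3 bond, both carbonyl groups and the benzylic C2–O bond of the flavanone react far more slowly, and the neutral medium leaves C2 untouched.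

Compound list
1 | phloroglucinol | Oc1cc(O)cc(O)c1 | starting material
2 | 5-(benzyloxy)benzene-1,3-diol | Oc1cc(O)cc(OCc2ccccc2)c1 | intermediate
3 | 1-(benzyloxy)-3,5-bis(methoxymethoxy)benzene | COCOc1cc(OCOC)cc(OCc2ccccc2)c1 | intermediate
4 | 3,4-bis(benzyloxy)benzaldehyde | O=Cc1ccc(OCc2ccccc2)c(OCc2ccccc2)c1 | starting material
5 | 4,5-bis(benzyloxy)-2-bromobenzaldehyde | O=Cc1cc(OCc2ccccc2)c(OCc2ccccc2)cc1Br | intermediate
6 | [4-(benzyloxy)-2,6-bis(methoxymethoxy)phenyl]lithium | [Li]c1c(OCOC)cc(OCc2ccccc2)cc1OCOC | intermediate (not isolated)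
7 | [4-(benzyloxy)-2,6-bis(methoxymethoxy)phenyl]zinc chloride | Cl[Zn]c1c(OCOC)cc(OCc2ccccc2)cc1OCOC | intermediate (not isolated)
8 | 4,5-bis(benzyloxy)-2-[4-(benzyloxy)-2,6-bis(methoxymethoxy)phenyl]benzaldehyde | O=Cc1cc(OCc2ccccc2)c(OCc2ccccc2)cc1-c1c(OCOC)cc(OCc2ccccc2)cc1OCOC | intermediate
9 | 2,4,6-trihydroxyacetophenone | CC(=O)c1c(O)cc(O)cc1O | starting material
10 | 1-[2,4-bis(benzyloxy)-6-hydroxyphenyl]ethan-1-one | CC(=O)c1c(O)cc(OCc2ccccc2)cc1OCc1ccccc1 | intermediate
11 | (E)-1-[2,4-bis(benzyloxy)-6-hydroxyphenyl]-3-{4,5-bis(benzyloxy)-2-[4-(benzyloxy)-2,6-bis(methoxymethoxy)phenyl]phenyl}prop-2-en-1-one | O=C(/C=C/c1cc(OCc2ccccc2)c(OCc2ccccc2)cc1-c1c(OCOC)cc(OCc2ccccc2)cc1OCOC)c1c(O)cc(OCc2ccccc2)cc1OCc1ccccc1 | intermediate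
12 | (2R)-5,7-bis(benzyloxy)-2-{4,5-bis(benzyloxy)-2-[4-(benzyloxy)-2,6-bis(methoxymethoxy)phenyl]phenyl}chroman-4-one | O=C1C[C@H](c2cc(OCc3ccccc3)c(OCc3ccccc3)cc2-c2c(OCOC)cc(OCc3ccccc3)cc2OCOC)Oc2cc(OCc3ccccc3)cc(OCc3ccccc3)c21 | intermediate
13 | (2R)-5,7-bis(benzyloxy)-2-{4,5-bis(benzyloxy)-2-[4-(benzyloxy)-2,6-dihydroxyphenyl]phenyl}chroman-4-one | O=C1C[C@H](c2cc(OCc3ccccc3)c(OCc3ccccc3)cc2-c2c(O)cc(OCc3ccccc3)cc2O)Oc2cc(OCc3ccccc3)cc(OCc3ccccc3)c21 | intermediate
14 | (2R)-5,7-bis(benzyloxy)-2-{4,5-bis(benzyloxy)-2-[4-(benzyloxy)-2,6-dihydroxy-3-iodophenyl]phenyl}chroman-4-one | O=C1C[C@H](c2cc(OCc3ccccc3)c(OCc3ccccc3)cc2-c2c(O)cc(OCc3ccccc3)c(I)c2O)Oc2cc(OCc3ccccc3)cc(OCc3ccccc3)c21 | intermediate (key-step precursor)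
15 | 3,4-bis(benzyloxy)phenylacetylene | C#Cc1ccc(OCc2ccccc2)c(OCc2ccccc2)c1 | intermediate
16 | carbon monoxide | [C-]#[O+] | starting material
17 | (2R)-5,7-bis(benzyloxy)-2-{4,5-bis(benzyloxy)-2-[4-(benzyloxy)-3-{3-[3,4-bis(benzyloxy)phenyl]prop-2-ynoyl}-2,6-dihydroxyphenyl]phenyl}chroman-4-one | O=C1C[C@H](c2cc(OCc3ccccc3)c(OCc3ccccc3)cc2-c2c(O)cc(OCc3ccccc3)c(C(=O)C#Cc3ccc(OCc4ccccc4)c(OCc4ccccc4)c3)c2O)Oc2cc(OCc3ccccc3)cc(OCc3ccccc3)c21 | intermediate (not isolated)
18 | (2R)-5,7-bis(benzyloxy)-2-{4,5-bis(benzyloxy)-2-[4-(benzyloxy)-3-{3-[3,4-bis(benzyloxy)phenyl]-3-(diethylamino)prop-2-enoyl}-2,6-dihydroxyphenyl]phenyl}chroman-4-one (alkene geometry not defined) | O=C1C[C@H](c2cc(OCc3ccccc3)c(OCc3ccccc3)cc2-c2c(O)cc(OCc3ccccc3)c(C(=O)C=C(N(CC)CC)c3ccc(OCc4ccccc4)c(OCc4ccccc4)c3)c2O)Oc2cc(OCc3ccccc3)cc(OCc3ccccc3)c21 | intermediate (not isolated)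
19 | 5-(benzyloxy)-8-{4,5-bis(benzyloxy)-2-[(2R)-5,7-bis(benzyloxy)-4-oxochroman-2-yl]phenyl}-2-[3,4-bis(benzyloxy)phenyl]-7-hydroxy-4H-chromen-4-one | O=C1C[C@H](c2cc(OCc3ccccc3)c(OCc3ccccc3)cc2-c2c(O)cc(OCc3ccccc3)c3c(=O)cc(-c4ccc(OCc5ccccc5)c(OCc5ccccc5)c4)oc23)Oc2cc(OCc3ccccc3)cc(OCc3ccccc3)c21 | intermediate (key-step product)
20 | 8-{2-[(2R)-5,7-dihydroxy-4-oxochroman-2-yl]-4,5-dihydroxyphenyl}-2-(3,4-dihydroxyphenyl)-5,7-dihydroxy-4H-chromen-4-one | O=C1C[C@H](c2cc(O)c(O)cc2-c2c(O)cc(O)c3c(=O)cc(-c4ccc(O)c(O)c4)oc23)Oc2cc(O)cc(O)c21 | target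

Total step count: 12. Longest linear sequence: 9 steps (steps 1, 2, 4, 6, 7, 8, 9, 11, 12).

Steps most likely to fail

Step 11. The aroylpalladium species may be captured by diethylamine or a phenol instead of the alkyne, the alkyne may couple without CO, and closure may go 5-exo. The amine may also open the flavanone, which erodes C2; the liberated enone would then be intercepted by the neighbouring resorcinol hydroxyl. The fallback sets out from 14 and returns at 19. Both phenols are acetylated (Ac2O, pyridine, cat. DMAP, CH2Cl2, 0 °C) to give the iodoresorcinol diacetate F1. Carbonylative Sonogashira coupling of F1 with 15 and 16 (PdCl2(PPh3)2, Et3N, THF, rt), run with no phenoxide present, should give the isolable ynone diacetate F2. Brief treatment of F2 with Et2NH in THF/EtOH at 0 °C → rt should cleave both acetates by aminolysis and close the pyranone through enaminone 18 to give 19.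

Step 7. Cyclisation of the hindered, hydrogen-bonded chalcone may be slow or incomplete, and facial selectivity may be poor, giving low enantiomeric excess. The fallback sets out from 11 and returns at 12. Thermal closure with NaOAc in EtOH at reflux gives the racemic flavanone F3. Kinetic resolution by asymmetric transfer hydrogenation (RuCl(p-cymene)[(S,S)-TsDPEN], HCO2H/Et3N, EtOAc, rt, stopped a little past half conversion) should reduce the (2S) enantiomer to the cis-(2S,4S)-flavan-4-ol F4. The fast-reacting antipode is assigned by analogy with simple flavanones and would be confirmed on a trial run. Unreacted (2R)-12 is then separated by chromatography.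

Step 4. Metalation may occur at a carbon flanked by benzyloxy and methoxymethoxy groups or at a benzylic position, and coupling at the congested biaryl bond may be slow with competing protodemetalation. The fallback sets out from 3 and returns at 8. Aryllithium 6 is quenched with 2-isopropoxy-4,4,5,5-tetramethyl-1,3,2-dioxaborolane to give the pinacol boronate F5, which can be purified free of regioisomers. Suzuki–Miyaura coupling of F5 with 5 (Pd(OAc)2, SPhos, K3PO4, toluene/H2O, 90 °C) should give 8.

Further compounds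
F1 | step 11 | (2R)-5,7-bis(benzyloxy)-2-{4,5-bis(benzyloxy)-2-[2,6-diacetoxy-4-(benzyloxy)-3-iodophenyl]phenyl}chroman-4-one | O=C1C[C@H](c2cc(OCc3ccccc3)c(OCc3ccccc3)cc2-c2c(OC(C)=O)cc(OCc3ccccc3)c(I)c2OC(C)=O)Oc2cc(OCc3ccccc3)cc(OCc3ccccc3)c21
F2 | step 11 | (2R)-5,7-bis(benzyloxy)-2-{4,5-bis(benzyloxy)-2-[2,6-diacetoxy-4-(benzyloxy)-3-{3-[3,4-bis(benzyloxy)phenyl]prop-2-ynoyl}phenyl]phenyl}chroman-4-one | O=C1C[C@H](c2cc(OCc3ccccc3)c(OCc3ccccc3)cc2-c2c(OC(C)=O)cc(OCc3ccccc3)c(C(=O)C#Cc3ccc(OCc4ccccc4)c(OCc4ccccc4)c3)c2OC(C)=O)Oc2cc(OCc3ccccc3)cc(OCc3ccccc3)c21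
F3 | step 7 | racemic 5,7-bis(benzyloxy)-2-{4,5-bis(benzyloxy)-2-[4-(benzyloxy)-2,6-bis(methoxymethoxy)phenyl]phenyl}chroman-4-one | O=C1CC(c2cc(OCc3ccccc3)c(OCc3ccccc3)cc2-c2c(OCOC)cc(OCc3ccccc3)cc2OCOC)Oc2cc(OCc3ccccc3)cc(OCc3ccccc3)c21
F4 | step 7 | (2S,4S)-5,7-bis(benzyloxy)-2-{4,5-bis(benzyloxy)-2-[4-(benzyloxy)-2,6-bis(methoxymethoxy)phenyl]phenyl}chroman-4-ol | O[C@H]1C[C@@H](c2cc(OCc3ccccc3)c(OCc3ccccc3)cc2-c2c(OCOC)cc(OCc3ccccc3)cc2OCOC)Oc2cc(OCc3ccccc3)cc(OCc3ccccc3)c21
F5 | step 4 | 2-[4-(benzyloxy)-2,6-bis(methoxymethoxy)phenyl]-4,4,5,5-tetramethyl-1,3,2-dioxaborolane | CC1(C)OB(OC1(C)C)c1c(OCOC)cc(OCc2ccccc2)cc1OCOC
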